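The numbers in the tables are simulated from invented constants, noise included.

At −20 °C, the north-east flask reads substrate at 0% by 0.333 min, while target reads 65% at 0.500 min and 51% at 2.50 min.

in all of them: substrate 20 mM
- north-east: partner 0.95 equiv; temperature −20 °C; the very flask that is asked about, followed so far
- north: partner 0.47 equiv; temperature −14 °C; run made earlier
- flask: partner 0.950 equiv; temperature −20 °C; time 3.0 min

- north-east (time / min: target / %, substrate / %): 0.200: 47, 1; 0.333: 61, 0; 0.500: 65, 0; 0.833: 59, 0; 1.33: 60, 0; 2.50: 51, 3
- north (time / s: target / %, substrate / %): 12.0: 33, 2; 25.0: 33, 0; 40.0: 34, 0; 50.0: 35, 0; 60.0: 32, 0; 80.0: 35, 3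

(each reading ± 2 percentage points)

- delta: change nothing and wait 6.0 min more
- epsilon: at 3.0 min take out 90% of the target then present, then wait 6.0 min
- alpha: at 3.0 min raise the temperature by 20 K, then wait 6.0 min
- eta: at 3.0 min add partner, 100% of the amount charged, then wait 6.0 min

- removed target is counted in
- steps thought possible: substrate -> open intermediate; partner -> second intermediate; open intermediate + second intermediate -> target; partner + target -> over-reaction product; open intermediate -> side product; target <-> isomer of the product
- additions bring no volume worth counting

1. target, in percent of the substrate first charged, at 3.0 min
2. what to do for the largest gain in target; "none" if nothing gains more than 2 percentage points (delta / epsilon / alpha / eta / none)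
3. target present, with what was taken out counted in, in percent of the substrate first charged, after alpha
4. target present, with what was taken out counted in, in percent of the substrate first charged, after eta

So you should count what the readings don't show. In this flask at 2.50 min, the charge less target and substrate comes to 46 percentage points. Call this the missing share: substrate charged, minus target, minus substrate, all in percent of the charge.

Now test it against partner, the limiting reagent at 0.950 equiv. Each target holds one partner and each over-reaction product holds two. So in this flask, partner can pay for at most 22 points of over-reaction product, which is less than the missing share. On these readings my reckoning therefore puts at least 24 points in open intermediate, side product or isomer. Isomer can return to target, so I would not answer "none".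

The forecast differs. It says 50% now, none as best, 41% after alpha and 5% after eta, holding that the fall “points to over-reaction with leftover partner”.

The flask gives 48.5% now. Its best choice is alpha, gaining 19 points against 16 points for epsilon, with 67.1% after alpha and 47.5% after eta.

    substrate → open intermediate (k = 0.410 s⁻¹, Ea = 56.0 kJ mol⁻¹)
    partner → second intermediate (k = 0.190 s⁻¹, Ea = 73.0 kJ mol⁻¹)
    open intermediate + second intermediate → target (k = 12.0 M⁻¹ s⁻¹, Ea = 38.0 kJ mol⁻¹)
    partner + target → over-reaction product (k = 0.0910 M⁻¹ s⁻¹, Ea = 36.0 kJ mol⁻¹)
    open intermediate → side product (k = 0.0220 s⁻¹, Ea = 75.0 kJ mol⁻¹)
    target ⇌ isomer of the product (K = 0.620, k = 0.00880 s⁻¹, Ea = 78.0 kJ mol⁻¹, ΔH = −40.0 kJ mol⁻¹)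
    (constants at −20 °C)

At 3.00 min, the missing share of this flask is 52 points. It holds isomer at 29.0%, side product at 22.4% and over-reaction product at 0.160%. The neighbour flask, the same but charged with 3.80 equiv of partner, has target at 58.0% at 3.00 min, so its missing share is 42 points. There the partner charged, net of target, could pay for more over-reaction product than that share, so the test sets no floor. Still, that neighbour flask holds over-reaction product at 1.39%, side product at 5.72% and isomer at 34.9%.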